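**Strategy.** Everything rests on disconnecting the aryl C–O bond of the 2,2-dimethylpyran ring fused to ring B: pyran O1 to C8a (chromene numbering; C4' of the flavanone). C8a lies para to C6, the carbon bearing flavanone C2, which at the aldehyde stage is a formyl group; this makes C8a an SNAr site. The key step closes the pyran in one operation by attack of a tertiary (Z)-allylic alkoxide on a 4-fluorobenzaldehyde. Its precursor is an open-chain fluoroarene carrying two C5 units, both unmasked by one Lindlar reduction; the tert-allyl ether next to fluorine later delivers the ring B prenyl group by Claisen rearrangement. C2 is set by a thiourea-catalysed oxa-Michael closure.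

Key step: step 5

Remark: the pyran-fused ring B is numbered as a chromene (O1, C2, C3, C4, C4a, C5 to C8, C8a); chromene C6 is C1' of the flavanone.
Remark: acetal 1 is taken as a catalogue compound (otherwise one step from 3-bromo-4-fluorobenzaldehyde and ethylene glycol).
Assumption: the quinidine-derived thiourea of step 11 is taken to give the 2S product; its quinine-derived pseudoenantiomer gives the antipode and would be used if the sense proves reversed.

**Route**

Step 1
Reactants: 1 2-(3-bromo-4-fluorophenyl)-1,3-dioxolane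
Product: 5 3-bromo-4-fluoro-5-hydroxybenzaldehyde, via aryllithium 2 (not isolated), via lithium arylborate 3 (not isolated), via phenol acetal 4 (not isolated)
Conditions: LiN(iPr)2, THF, −78 °C; B(OMe)3, −78 → 0 °C; 30% H2O2, AcOH, 0 °C → rt; then 2 M HCl, THF, rt
Reagents that add atoms: hydrogen peroxide OO; water O
Why: Directed ortho-metalation, in which the amide base removes the most acidic ring proton (ortho to fluorine, meta to bromine) at a temperature where the ortho-fluoroaryllithium does not lose LiF, followed by borylation, oxidative ipso-hydroxylation of the borate and acid hydrolysis of the dioxolane.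

Step 2
Reactants: 5 3-bromo-4-fluoro-5-hydroxybenzaldehyde; 6 2-methylbut-3-yn-2-ol
Product: 7 4-fluoro-3-hydroxy-5-(3-hydroxy-3-methylbut-1-yn-1-yl)benzaldehyde
Conditions: PdCl2(PPh3)2 (3 mol %), CuI (5 mol %), Et3N, THF, 60 °C
Reagents that add atoms: none
Why: Sonogashira coupling of the aryl bromide with the terminal alkyne, in which the C–F bond is inert to zerovalent palladium and the phenol, not being ortho to the new alkyne, cannot close a benzofuran.

Step 3
Reactants: 7 4-fluoro-3-hydroxy-5-(3-hydroxy-3-methylbut-1-yn-1-yl)benzaldehyde; 8 3-chloro-3-methylbut-1-yne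
Product: 9 4-fluoro-3-(3-hydroxy-3-methylbut-1-yn-1-yl)-5-[(2-methylbut-3-yn-2-yl)oxy]benzaldehyde
Conditions: CuCl2·2H2O (1 mol %), DBU, MeCN, 0 °C
Reagents that add atoms: none
Why: Copper-catalysed propargylic substitution (through a copper allenylidene) alkylates the acidic, electron-poor phenol and not the tertiary alcohol, giving the tertiary aryl propargyl ether.

Step 4
Reactants: 9 4-fluoro-3-(3-hydroxy-3-methylbut-1-yn-1-yl)-5-[(2-methylbut-3-yn-2-yl)oxy]benzaldehyde
Product: 10 4-fluoro-3-[(1Z)-3-hydroxy-3-methylbut-1-en-1-yl]-5-[(2-methylbut-3-en-2-yl)oxy]benzaldehyde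
Conditions: H2 (1 atm, 2 equiv taken up), Pd/CaCO3 poisoned with Pb(OAc)2 (Lindlar catalyst), quinoline, EtOAc, rt
Reagents that add atoms: none
Why: Lindlar semi-hydrogenation adds H2 syn on the poisoned palladium surface, so the aryl alkyne should become the Z alkene and the terminal alkyne the vinyl group in one operation, with quinoline holding back over-reduction.

Step 5
Reactants: 10 4-fluoro-3-[(1Z)-3-hydroxy-3-methylbut-1-en-1-yl]-5-[(2-methylbut-3-en-2-yl)oxy]benzaldehyde
Product: 13 2,2-dimethyl-8-[(2-methylbut-3-en-2-yl)oxy]-2H-chromene-6-carbaldehyde, via sodium alkoxide 11 (not isolated), via Meisenheimer adduct 12 (not isolated)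
Conditions: NaH (1.2 equiv), THF/DMF 4:1, 0 °C → rt
Reagents that add atoms: none
Why: NaH converts the tertiary alcohol of 10 into alkoxide 11, whose oxygen adds to the fluorine-bearing carbon (the future C8a) to give Meisenheimer adduct 12 with the charge delocalised into the para formyl group, and loss of fluoride restores the arene (addition–elimination SNAr). The closest known reaction type is the intramolecular SNAr O-arylation of alkoxides on fluoroarenes activated by a para or ortho carbonyl group, as used for chromans and related benzo-fused ethers. The one ring closed is the 2H-pyran, by a six-membered attack (6-exo-trig, counting the C8a=C8 π bond) of O1 on C8a, which the Z double bond makes possible by holding the carbinol beside the C–F carbon. No stereocentre is formed. The step needs chemoselectivity for C8a over the formyl carbon and over bimolecular substitution: addition of the alkoxide to the aldehyde is reversible and leads nowhere, fluoride is the only leaving group on the ring, the intramolecular closure outpaces any intermolecular path, and the tert-allyl ether masks the neighbouring phenol, whose anion would otherwise switch off the ring.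

Step 6
Reactants: 13 2,2-dimethyl-8-[(2-methylbut-3-en-2-yl)oxy]-2H-chromene-6-carbaldehyde
Product: 16 8-(methoxymethoxy)-2,2-dimethyl-7-(3-methylbut-2-en-1-yl)-2H-chromene-6-carbaldehyde, via ortho-dienone 14 (not isolated), via phenol 15 (not isolated)
Conditions: PhMe, 120 °C, sealed tube; then iPr2NEt, MOMCl, 0 °C → rt
Reagents that add atoms: chloromethyl methyl ether COCCl
Why: Aromatic Claisen rearrangement, in which the 1,1-dimethylallyl ether shifts [3,3] to C7 (the only hydrogen-bearing ortho carbon, since a shift to C8a cannot be followed by enolisation and is reversible), dienone 14 tautomerises to phenol 15 carrying the linear prenyl group, and the phenol is then capped by O-alkylation with MOMCl.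

Step 7
Reactants: 17 1-(2,4,6-trihydroxyphenyl)ethan-1-one; 18 1-bromo-3-methylbut-2-ene
Product: 19 1-[2,4,6-trihydroxy-3-(3-methylbut-2-en-1-yl)phenyl]ethan-1-one
Conditions: DBU, THF, 0 °C → rt (17 in excess)
Reagents that add atoms: none
Why: C-alkylation of the ambident phloroglucinol-type phenoxide by the soft allylic bromide (phenoxide C-prenylation), with the acetophenone in excess to limit double prenylation.

Step 8
Reactants: 19 1-[2,4,6-trihydroxy-3-(3-methylbut-2-en-1-yl)phenyl]ethan-1-one
Product: 20 1-[2-hydroxy-4,6-bis(methoxymethoxy)-3-(3-methylbut-2-en-1-yl)phenyl]ethan-1-one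
Conditions: MOMCl (2.2 equiv), iPr2NEt, CH2Cl2, 0 °C → rt
Reagents that add atoms: chloromethyl methyl ether COCCl
Why: Williamson-type O-alkylation, in which the non-chelated 4-OH and then the less hindered 6-OH should react while the 2-OH, flanked by acetyl and prenyl and hydrogen-bonded to the carbonyl, stays free.

Step 9
Reactants: 20 1-[2-hydroxy-4,6-bis(methoxymethoxy)-3-(3-methylbut-2-en-1-yl)phenyl]ethan-1-one
Product: 22 tert-butyl 3-[2-hydroxy-4,6-bis(methoxymethoxy)-3-(3-methylbut-2-en-1-yl)phenyl]-3-oxopropanoate, via dilithium enolate 21 (not isolated)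
Conditions: LiN(SiMe3)2 (3.2 equiv), THF, −78 °C; Boc2O (1.05 equiv), −78 → −40 °C; aq NH4Cl
Reagents that add atoms: di-tert-butyl dicarbonate CC(C)(C)OC(=O)OC(=O)OC(C)(C)C
Why: Claisen-type C-acylation, in which the methyl-ketone enolate carbon of dianion 21 is more nucleophilic than the hindered chelated phenoxide and attacks Boc2O, the third equivalent of base then deprotonating the β-keto ester so that it is not acylated again.

Step 10
Reactants: 22 tert-butyl 3-[2-hydroxy-4,6-bis(methoxymethoxy)-3-(3-methylbut-2-en-1-yl)phenyl]-3-oxopropanoate; 16 8-(methoxymethoxy)-2,2-dimethyl-7-(3-methylbut-2-en-1-yl)-2H-chromene-6-carbaldehyde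
Product: 23 tert-butyl 2-[2-hydroxy-4,6-bis(methoxymethoxy)-3-(3-methylbut-2-en-1-yl)benzoyl]-3-[8-(methoxymethoxy)-2,2-dimethyl-7-(3-methylbut-2-en-1-yl)-2H-chromen-6-yl]prop-2-enoate (E/Z mixture)
Conditions: piperidine (10 mol %), AcOH (10 mol %), 4 Å molecular sieves, PhMe, rt
Reagents that add atoms: none
Why: Knoevenagel condensation under piperidinium acetate catalysis with removal of water, kept at room temperature so that the free 2-OH does not close in an uncatalysed, racemic sense.

Step 11
Reactants: 23 tert-butyl 2-[2-hydroxy-4,6-bis(methoxymethoxy)-3-(3-methylbut-2-en-1-yl)benzoyl]-3-[8-(methoxymethoxy)-2,2-dimethyl-7-(3-methylbut-2-en-1-yl)-2H-chromen-6-yl]prop-2-enoate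
Product: 26 (2S)-5,7-bis(methoxymethoxy)-2-[8-(methoxymethoxy)-2,2-dimethyl-7-(3-methylbut-2-en-1-yl)-2H-chromen-6-yl]-8-(3-methylbut-2-en-1-yl)-2,3-dihydro-4H-chromen-4-one, via cyclised tert-butyl ester 24 (not isolated), via keto acid 25 (not isolated)
Conditions: thiourea from 9-amino-9-deoxy-epi-quinidine and 3,5-(CF3)2C6H3NCS (10 mol %), PhMe, −25 °C; then anhydrous TsOH (0.5 equiv), 80 °C
Reagents that add atoms: none
Why: Asymmetric intramolecular oxa-Michael addition under bifunctional cinchona-thiourea catalysis, in which the thiourea binds the β-keto ester, the quinuclidine deprotonates the phenol and the catalyst pocket delivers the phenoxide to one face of the alkylidene to set C2 as S, after which acid cleaves the tert-butyl ester by E1 loss of isobutene and keto acid 25 decarboxylates while the MOM acetals, lacking a nucleophile, should persist.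

Step 12
Reactants: 26 (2S)-5,7-bis(methoxymethoxy)-2-[8-(methoxymethoxy)-2,2-dimethyl-7-(3-methylbut-2-en-1-yl)-2H-chromen-6-yl]-8-(3-methylbut-2-en-1-yl)-2,3-dihydro-4H-chromen-4-one
Product: 27 (2S)-5,7-dihydroxy-2-[8-hydroxy-2,2-dimethyl-7-(3-methylbut-2-en-1-yl)-2H-chromen-6-yl]-8-(3-methylbut-2-en-1-yl)-2,3-dihydro-4H-chromen-4-one
Conditions: 3 M aq HCl, MeOH, 40 °C
Reagents that add atoms: none
Why: Acid-catalysed acetal exchange with methanol removes the three MOM groups as dimethoxymethane under conditions mild enough that the phenols should not add across the prenyl double bonds and the flavanone ring should not open, so the 2S centre is kept.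

**Compound list**

1 | 2-(3-bromo-4-fluorophenyl)-1,3-dioxolane | Fc1ccc(cc1Br)C1OCCO1 | starting material
2 | [3-bromo-5-(1,3-dioxolan-2-yl)-2-fluorophenyl]lithium | [Li]c1cc(cc(Br)c1F)C1OCCO1 | intermediate
3 | lithium [3-bromo-5-(1,3-dioxolan-2-yl)-2-fluorophenyl]trimethoxyborate | [Li+].CO[B-](OC)(OC)c1cc(cc(Br)c1F)C1OCCO1 | intermediate
4 | 3-bromo-5-(1,3-dioxolan-2-yl)-2-fluorophenol | Oc1cc(cc(Br)c1F)C1OCCO1 | intermediate
5 | 3-bromo-4-fluoro-5-hydroxybenzaldehyde | O=Cc1cc(O)c(F)c(Br)c1 | intermediate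
6 | 2-methylbut-3-yn-2-ol | CC(C)(O)C#C | starting material
7 | 4-fluoro-3-hydroxy-5-(3-hydroxy-3-methylbut-1-yn-1-yl)benzaldehyde | O=Cc1cc(O)c(F)c(C#CC(C)(C)O)c1 | intermediate
8 | 3-chloro-3-methylbut-1-yne | CC(C)(Cl)C#C | starting material
9 | 4-fluoro-3-(3-hydroxy-3-methylbut-1-yn-1-yl)-5-[(2-methylbut-3-yn-2-yl)oxy]benzaldehyde | O=Cc1cc(OC(C)(C)C#C)c(F)c(C#CC(C)(C)O)c1 | intermediate
10 | 4-fluoro-3-[(1Z)-3-hydroxy-3-methylbut-1-en-1-yl]-5-[(2-methylbut-3-en-2-yl)oxy]benzaldehyde | O=Cc1cc(OC(C)(C)C=C)c(F)c(/C=C\C(C)(C)O)c1 | intermediate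
11 | sodium (3Z)-4-{2-fluoro-5-formyl-3-[(2-methylbut-3-en-2-yl)oxy]phenyl}-2-methylbut-3-en-2-olate | [Na+].[O-]C(C)(C)/C=C\c1cc(C=O)cc(OC(C)(C)C=C)c1F | intermediate
12 | Meisenheimer adduct: sodium {8a-fluoro-2,2-dimethyl-8-[(2-methylbut-3-en-2-yl)oxy]-2H-chromen-6(8aH)-ylidene}methanolate (racemic at C8a) | [Na+].[O-]C=C1C=C2C=CC(C)(C)OC2(F)C(OC(C)(C)C=C)=C1 | intermediate
13 | 2,2-dimethyl-8-[(2-methylbut-3-en-2-yl)oxy]-2H-chromene-6-carbaldehyde | CC1(C)C=Cc2cc(C=O)cc(OC(C)(C)C=C)c2O1 | intermediate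
14 | 2,2-dimethyl-7-(3-methylbut-2-en-1-yl)-8-oxo-7,8-dihydro-2H-chromene-6-carbaldehyde (racemic at C7) | CC(C)=CCC1C(C=O)=CC2=C(OC(C)(C)C=C2)C1=O | intermediate
15 | 8-hydroxy-2,2-dimethyl-7-(3-methylbut-2-en-1-yl)-2H-chromene-6-carbaldehyde | CC(C)=CCc1c(C=O)cc2C=CC(C)(C)Oc2c1O | intermediate
16 | 8-(methoxymethoxy)-2,2-dimethyl-7-(3-methylbut-2-en-1-yl)-2H-chromene-6-carbaldehyde | CC(C)=CCc1c(C=O)cc2C=CC(C)(C)Oc2c1OCOC | intermediate
17 | 1-(2,4,6-trihydroxyphenyl)ethan-1-one | CC(=O)c1c(O)cc(O)cc1O | starting material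
18 | 1-bromo-3-methylbut-2-ene (prenyl bromide) | CC(C)=CCBr | starting material
19 | 1-[2,4,6-trihydroxy-3-(3-methylbut-2-en-1-yl)phenyl]ethan-1-one | CC(=O)c1c(O)cc(O)c(CC=C(C)C)c1O | intermediate
20 | 1-[2-hydroxy-4,6-bis(methoxymethoxy)-3-(3-methylbut-2-en-1-yl)phenyl]ethan-1-one | CC(=O)c1c(OCOC)cc(OCOC)c(CC=C(C)C)c1O | intermediate
21 | dilithium salt (phenoxide and ketone enolate) of 20 | C=C(O[Li])c1c(OCOC)cc(OCOC)c(CC=C(C)C)c1O[Li] | intermediate
22 | tert-butyl 3-[2-hydroxy-4,6-bis(methoxymethoxy)-3-(3-methylbut-2-en-1-yl)phenyl]-3-oxopropanoate | CC(C)(C)OC(=O)CC(=O)c1c(OCOC)cc(OCOC)c(CC=C(C)C)c1O | intermediate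
23 | tert-butyl 2-[2-hydroxy-4,6-bis(methoxymethoxy)-3-(3-methylbut-2-en-1-yl)benzoyl]-3-[8-(methoxymethoxy)-2,2-dimethyl-7-(3-methylbut-2-en-1-yl)-2H-chromen-6-yl]prop-2-enoate (E/Z mixture) | CC(C)(C)OC(=O)C(=Cc1cc2C=CC(C)(C)Oc2c(OCOC)c1CC=C(C)C)C(=O)c1c(OCOC)cc(OCOC)c(CC=C(C)C)c1O | intermediate
24 | tert-butyl (2S)-5,7-bis(methoxymethoxy)-2-[8-(methoxymethoxy)-2,2-dimethyl-7-(3-methylbut-2-en-1-yl)-2H-chromen-6-yl]-8-(3-methylbut-2-en-1-yl)-4-oxo-3,4-dihydro-2H-chromene-3-carboxylate (C3 epimers and enol) | CC(C)=CCc1c([C@@H]2C(C(=O)OC(C)(C)C)C(=O)c3c(OCOC)cc(OCOC)c(CC=C(C)C)c3O2)cc2c(c1OCOC)OC(C)(C)C=C2 | intermediate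
25 | (2S)-5,7-bis(methoxymethoxy)-2-[8-(methoxymethoxy)-2,2-dimethyl-7-(3-methylbut-2-en-1-yl)-2H-chromen-6-yl]-8-(3-methylbut-2-en-1-yl)-4-oxo-3,4-dihydro-2H-chromene-3-carboxylic acid | CC(C)=CCc1c([C@@H]2C(C(=O)O)C(=O)c3c(OCOC)cc(OCOC)c(CC=C(C)C)c3O2)cc2c(c1OCOC)OC(C)(C)C=C2 | intermediate
26 | (2S)-5,7-bis(methoxymethoxy)-2-[8-(methoxymethoxy)-2,2-dimethyl-7-(3-methylbut-2-en-1-yl)-2H-chromen-6-yl]-8-(3-methylbut-2-en-1-yl)-2,3-dihydro-4H-chromen-4-one | CC(C)=CCc1c([C@@H]2CC(=O)c3c(OCOC)cc(OCOC)c(CC=C(C)C)c3O2)cc2c(c1OCOC)OC(C)(C)C=C2 | intermediate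
27 | (2S)-5,7-dihydroxy-2-[8-hydroxy-2,2-dimethyl-7-(3-methylbut-2-en-1-yl)-2H-chromen-6-yl]-8-(3-methylbut-2-en-1-yl)-2,3-dihydro-4H-chromen-4-one | CC(C)=CCc1c([C@@H]2CC(=O)c3c(O)cc(O)c(CC=C(C)C)c3O2)cc2c(c1O)OC(C)(C)C=C2 | target

**Step count and risk**

Total step count: 12. Longest linear sequence: 9 (steps 1 to 6, then 10 to 12).

The three steps most likely to fail:

1. Step 11 (oxa-Michael closure and decarboxylation). What may go wrong: poor facial selectivity in the closure, because the aroyl ring is substituted at both ortho positions and the attacking phenol is flanked by a prenyl group; and loss of MOM groups during the acidic decarboxylation, followed by addition of the freed phenols across the prenyl double bonds. Fallback: setting out from acetophenone 20 and aldehyde 16, a Claisen–Schmidt condensation (KOH, EtOH/H2O, rt) should give the (E)-2'-hydroxychalcone F1. NaOAc in refluxing EtOH should close it to the racemic tri-MOM flavanone F2. Kinetic resolution by asymmetric transfer hydrogenation (RuCl(p-cymene)[(R,R)-TsDPEN], HCO2H/Et3N, rt, stopped near half conversion) should reduce the 2R ketone to the cis-flavan-4-ol F3 and leave the 2S ketone. That ketone is compound 26, where the route is rejoined.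

2. Step 4 (double semi-hydrogenation). What may go wrong: over-reduction of the monosubstituted vinyl group or of the styrenyl double bond while the second alkyne is still being consumed, and partial Z to E isomerisation. Fallback: setting out from 7, the aryl alkyne alone is reduced by a dissolving-metal cis-reduction (zinc dust activated with Cu(OAc)2 and AgNO3, MeOH/H2O, 40 °C), which does not touch alkenes, to give the Z-alkenyl phenol F4. The copper-catalysed propargylation of step 3 with 8 should then give the propargyl ether F5. A short Lindlar reduction of the terminal alkyne only (H2, Pd/CaCO3 poisoned with Pb(OAc)2, quinoline) returns to 10.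

3. Step 1 (metalation and hydroxylation). What may go wrong: competing deprotonation next to bromine, or loss of LiF from the ortho-fluoroaryllithium to an aryne before the borate is formed. Fallback: setting out from 1, an iridium-catalysed C–H borylation ([Ir(OMe)(cod)]2, 4,4'-di-tert-butyl-2,2'-bipyridine, B2pin2, THF, 80 °C) should functionalise the only ring C–H without a large neighbour, the one ortho to fluorine, to give the pinacol boronate F6. Oxidation (30% H2O2, aq NaOH, 0 °C) should give phenol acetal 4, where the route is rejoined; 4 is hydrolysed to 5 as in step 1.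

**Further compounds**

F1 | step 11 | (2E)-1-[2-hydroxy-4,6-bis(methoxymethoxy)-3-(3-methylbut-2-en-1-yl)phenyl]-3-[8-(methoxymethoxy)-2,2-dimethyl-7-(3-methylbut-2-en-1-yl)-2H-chromen-6-yl]prop-2-en-1-one | O=C(/C=C/c1cc2C=CC(C)(C)Oc2c(OCOC)c1CC=C(C)C)c1c(OCOC)cc(OCOC)c(CC=C(C)C)c1O
F2 | step 11 | racemic 5,7-bis(methoxymethoxy)-2-[8-(methoxymethoxy)-2,2-dimethyl-7-(3-methylbut-2-en-1-yl)-2H-chromen-6-yl]-8-(3-methylbut-2-en-1-yl)-2,3-dihydro-4H-chromen-4-one | CC(C)=CCc1c(C2CC(=O)c3c(OCOC)cc(OCOC)c(CC=C(C)C)c3O2)cc2c(c1OCOC)OC(C)(C)C=C2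
F3 | step 11 | (2R,4R)-5,7-bis(methoxymethoxy)-2-[8-(methoxymethoxy)-2,2-dimethyl-7-(3-methylbut-2-en-1-yl)-2H-chromen-6-yl]-8-(3-methylbut-2-en-1-yl)-3,4-dihydro-2H-chromen-4-ol | CC(C)=CCc1c([C@H]2C[C@@H](O)c3c(OCOC)cc(OCOC)c(CC=C(C)C)c3O2)cc2c(c1OCOC)OC(C)(C)C=C2
F4 | step 4 | 4-fluoro-3-hydroxy-5-[(1Z)-3-hydroxy-3-methylbut-1-en-1-yl]benzaldehyde | O=Cc1cc(O)c(F)c(/C=C\C(C)(C)O)c1
F5 | step 4 | 4-fluoro-3-[(1Z)-3-hydroxy-3-methylbut-1-en-1-yl]-5-[(2-methylbut-3-yn-2-yl)oxy]benzaldehyde | O=Cc1cc(OC(C)(C)C#C)c(F)c(/C=C\C(C)(C)O)c1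
F6 | step 1 | 2-[3-bromo-4-fluoro-5-(4,4,5,5-tetramethyl-1,3,2-dioxaborolan-2-yl)phenyl]-1,3-dioxolane | CC1(C)OB(OC1(C)C)c1cc(cc(Br)c1F)C1OCCO1
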